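(The earlier runs and the new flask come from a simulation from invented constants, and the scatter is random.)

If the blue run were just the green run over again, you would write down 0.2946 M at 67 min, which is 98.2% of the Xa charged. But blue holds 0.990 M of Xb instead of 0.330 M, so the job is to reckon the correction and leave the rest to the green readings.

| setting | teal | ochre | green | violet | blue |
|---|---|---|---|---|---|
| Xa | 0.300 M | 0.180 M | 0.300 M | 0.300 M | 0.300 M |
| Xb | 0.330 M | 0.210 M | 0.330 M | 0.660 M | 0.990 M |
| Xc | 0.0150 M | 0.0150 M | 0.0450 M | 0.0150 M | 0.0450 M |
| time |  |  |  |  | 67 min |

| run | time / min | [Xp] / M |
|---|---|---|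
| teal run | 2.7 | 0.0075 |
| teal run | 6.0 | 0.0186 |
| teal run | 13 | 0.0415 |
| teal run | 30 | 0.0917 |
| teal run | 67 | 0.1610 |
| ochre run | 2.7 | 0.0050 |
| ochre run | 6.0 | 0.0141 |
| ochre run | 13 | 0.0305 |
| ochre run | 30 | 0.0694 |
| ochre run | 67 | 0.1180 |
| green run | 2.7 | 0.0190 |
| green run | 6.0 | 0.0524 |
| green run | 13 | 0.1159 |
| green run | 30 | 0.2224 |
| green run | 67 | 0.2946 |
| violet run | 2.7 | 0.0105 |
| violet run | 6.0 | 0.0231 |
| violet run | 13 | 0.0491 |
| violet run | 30 | 0.1005 |
| violet run | 67 | 0.1567 |

(scatter of a reading: 9 × 10⁻⁴ M)

- the exponent of [Xc] in the starting rate at the charge of the teal run (at the point where two percent of the Xa have become Xp)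
- the exponent of [Xa] in the starting rate at the charge of the teal run (at the point where two percent of the Xa have become Xp) (one fixed amount of Xp, the same in the runs compared)
- the ochre run starts with 0.120 M less of Xa and of Xb than the teal run, and with no Xp. Compared where both hold the same amount of Xa, once fifteen percent of what the ochre run was charged with has turned into Xp, is the ochre run faster, slower or alike (within a tenth)?
- Xp in the blue run at 67 min, as a share of the Xa charged

- Overall: Xa + Xb -> Xp, with Xc as catalyst.
- Constant volume, constant temperature.
- The analysis sees a species whether free or bound.
- An order is taken over about fifteen percent of the charge, up and down.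

Start with what extra Xb does in violet against teal. Between the first and third readings violet makes Xp at 0.00375 M/min and teal at 0.00330 M/min, so violet is faster early. Yet violet ends lower, at 0.1567 M against 0.1610 M. Between the last two readings, violet makes 0.00152 M/min and teal 0.00187 M/min.

So define the fade constant of a run: the natural logarithm of its early rate over its late rate, divided by the 40.6 min between the middles of those two windows, an apparent first-order decay constant. For teal it reads 0.0139 /min, for violet 0.0222 /min.

You may object that this is simply Xa falling. Then compare like with like: teal's late window holds about 0.174 M of Xa, while ochre's early window holds about 0.162 M, yet ochre runs at 0.00248 M/min, faster than teal's 0.00187 M/min. A run's age therefore counts, though the fade constant still carries some of the fall in Xa.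

Now scale to blue. Between teal and violet, the fade grows as [Xb] to the power 0.672 and the early rate as [Xb] to the power 0.183. Blue has the Xa and Xc charges of green and differs from it in Xb, so I scale from green, not from teal, whose Xc is 0.0150 M against green's 0.0450 M. In the same two windows green makes Xp at 0.00941 M/min and 0.00195 M/min, so green's fade constant reads 0.0387 /min, which is 2.78 times teal's. Blue should then fade at 0.0810 /min and start from green's early rate raised to 0.0115 M/min.

Integrating a fading rate over 67 min, with the rate taken back to time zero, offers 0.305 M in green and 0.267 M in blue. The green figure stands above green's last reading of 0.2946 M, so the integral is no product forecast by itself. But their ratio, 0.876, can serve as the correction, since the Xa charge is the same on both sides. Applied to green's reading it gives 0.258 M, or 86.0% of the Xa charged. The doubt that remains is that green's late window holds about 0.0415 M of Xa against teal's 0.174 M, so a ratio built on green's fade constant is rough, but this is the number I commit to.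

The forecast says 0.97 for the order in Xc, 0.3 for the order in Xa, faster for ochre and 80% for blue, on the ground that “The runs suggest a catalyst that partly saturates in Xa and dies during the run”. Its blue figure lies below mine.

The steps in the flask are these:

    Xc + Xa → Xc.Xa (8.400 /M/min)
    Xc.Xa + Xb → Z (5.904 /M/min)
    Z → Xp + Xc (0.7560 /min)
    Xc + Xb → L + Xb (1.128 /M/min)
    2 Xb ⇌ Xb2, settled at all times (18.00 /M)

The blue run gives 90.9%, and the other answers are 0.88, 0.13 and faster. A power-law fit to the runs gave 98.2% for the blue run. Blue's Xp over green's reading comes to 0.926, beside the reckoned 0.876. Now take the fade constant to ochre, whose late readings it has not used: teal's 0.0139 /min, scaled to 0.210 M of Xb, gives 0.0103 /min. With ochre's early rate this puts half of its Xa turned at 41.1 min, and the ochre run reached that point at 42.3 min.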